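If this flask were to stall, the acid set free would have to leave too slowly, so I turned the question round and asked how fast it must leave.

    electrophile + nucleophile → acid set free + product (k1 = 0.015 M⁻¹ s⁻¹)
    nucleophile + acid set free ⇌ protonated nucleophile, settled at all times (K2 = 3600 M⁻¹)
    acid set free + free base ⇌ salt of the base (K3 = 34 M⁻¹, k3 = 0.18 M⁻¹ s⁻¹)
    acid set free → by-product carried off (k4 = 0.0019 s⁻¹)
    solid electrophile ⇌ electrophile, rate k5*(cs5 - [electrophile]) while solid is left; crystals form when [electrophile] > cs5 (cs5 = 35 mM, k5 = 2.8 × 10⁻⁴ s⁻¹)

solid electrophile 0.050 M; nucleophile 0.0650 M; free base 0.0750 M; time 10 h

- solid electrophile is a solid; its amount is given per volume of the solution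
- at the start none of the solid electrophile is in solution
- what has only dissolved of solid electrophile counts as not reacted
- run time (flask): 10 h

* part of the solid electrophile that has reacted (what has only dissolved counts as not reacted) at 10 h
* share of the unused nucleophile that is free and not bound as protonated nucleophile, at 10 h

In this flask the nucleophile takes up the acid ahead of the free base, since at the start 230 for the nucleophile stands far above 2.5 for the free base. Full conversion leaves 0.0150 M of nucleophile in both forms. Setting aside what the free base and the free acid hold, that much acid stays bound, so I estimated that about 0.0350 M must be carried off. I called this the debt.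

The fast balance makes [acid set free] equal to the ratio [protonated nucleophile]/[nucleophile] over its constant. The loss therefore integrates in closed form: at a ratio of one it runs at 0.00190 M h⁻¹, and the amount lost is that rate times the mean ratio times the time. The needed ratio, the debt over that rate and the run time, is 1.84.

Could this flask keep that up? Acid made equals acid lost at a ratio of 2.53, if I set [electrophile] and [protonated nucleophile] each near 0.0150 M. That is more than needed. At that ratio the debt takes 7.28 h, inside 10 h, so I committed to a small rest of electrophile.

The forecast gave 98% (95% to 99.5%) and 50% (38% to 65%), holding that “the nucleophile takes up the acid”.

The simulation gave 97.7% and 50.8%. By 10.0 h this flask had 0.0400 M of by-product carried off, more than the debt. Divided by the loss at ratio one and the run time, that is a mean ratio of 2.10, above the needed 1.84.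

In the neighbour with 0.039 M of nucleophile, the nucleophile is the limiting reagent at 0.780 equiv, so product stops at 78.0%, and the needed ratio is 2.05. The neighbour gave 75.1%, short of that ceiling, with 0.0364 M carried off, a mean ratio of 1.92, below the ratio it needed.

The numbers were set for the occasion, and the outcome is calculated.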